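## Structural features

1. The target is a C20 bromolabdane (labdane numbering; 3S,5R,8R,9R,10S,13R,14S). A trans-decalin (rings A and B) shares its C8–C9 bond with an eight-membered cyclic ether (ring C: O, C8, C9, C11, C12, C13, C14, C15), and ring C carries a cis-fused trisubstituted epoxide on C13–C14.
2. On the decalin, C10 (quaternary), C9 and C8 (axial C17 methyl, equatorial ether oxygen) stand next to each other, C5 adjoins C10, and C3 carries an equatorial (β) bromine beside the C4 gem-dimethyl group. The adjacent pair C13/C14 is insulated from these five centres by C11–C12 on one side and O–C15 on the other.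
3. The fragile groups are the epoxide (acids, Lewis acids), the tertiary C8–O bond (ionisation, then elimination or re-closure to a six-membered ether at C13) and the secondary bromide (strong reductants, low-valent metals).
4. The first real difficulty is C3–Br. The carbon is neopentyl, so SN2 displacement is closed, ionisation ends in ring contraction or methyl shift, and the nearest heteroatom (O on C8) is six bonds away, so nothing can direct a reagent.
5. The second difficulty is ring C, a medium ring closed onto a hindered tertiary oxygen, for which every cationic or π-allyl closure has a faster six-membered alternative at C13.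
6. Rings A and B with C5, C8, C9, C10, the C8 oxygen and the C11–C13/C16 chain are, atom for atom and in the right absolute sense, those of (−)-sclareol. On the decalin the target differs only by one substituent in place of the equatorial hydrogen of the C3 methylene of ring A.
7. The key step exploits this feature. The hydrocarbon end of the rigid decalin (ring A, C3–H next to the C4 gem-dimethyl group) lies opposite the polar end (oxygens on C8 and C13), so a P450 pocket, and not innate C–H reactivity, chooses C3.
8. In one sentence, the route is the enzymatic hydroxylation of the unactivated C3 methylene of sclareol, whereas the route most chemists would draw first is a bromonium-initiated polyene cyclisation.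

## Logic of the disconnections

**13 from 12.** Bonds cut: C2–H and the axial (α) C3–H.
- Reason: an equatorial bromide on a neopentyl carbon cannot be made by substitution. It results if bromine already sits on an sp2 C3 and hydrogen arrives last, from the α face.
- Gain: the C3 stereocentre disappears, and C3–Br becomes an alkenyl bromide that is inert to bases, Ru carbenes and dioxiranes.
- Demand: a hydrogenation that keeps C–Br and the epoxide, puts the first H on C2 and the second on C3 anti to the axial C4 methyl, and finds no other alkene. It is therefore the last step.

**12 from 11.** Bonds cut: C13–O and C14–O of the epoxide.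
- Reason: a syn oxygen transfer to a Z-alkene gives the cis fusion automatically.
- Gain: two stereocentres and the most acid-labile group are removed.
- Demand: attack on one face of C13=C14, which the conformation of ring C must provide, and preference for this electron-rich alkene over the bromoalkene.

**11 from 10.** Bond cut: C13=C14.
- Reason: it is the only bond of ring C whose formation has no six-membered competitor and does not touch the hindered C8–O bond.
- Gain: the medium ring opens to two terminal alkenes.
- Demand: metathesis onto a 1,1-disubstituted alkene in an eight-membered closure. The gauche, diequatorial O–C8–C9–C11 array and the fully substituted C8 help.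

**10 from 9.** Bond cut: O–C15.
- Reason: C14 and C15 come in as an allyl group on the oxygen that the starting material already holds at C8, so C8 is never ionised.
- Gain: a three-carbon reagent is split off.
- Demand: alkylation of a hindered tertiary alkoxide, so no enolisable or base-labile group may be present.

**9 from 8.** Bond cut: C3–Br (sp2).
- Reason: halide is exchanged at an sp2 carbon, where the neopentyl environment does not forbid substitution through a metal.
- Gain: bromine is traced to a bromide salt.
- Demand: neutral conditions that spare the tertiary alcohol and the acid-sensitive isopropenyl group.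

**8 from 7.** Bonds cut: the enol O–S bond; the C2=C3 bond returns to C2–H and C3=O.
- Reason: C4 is quaternary, so the ketone can enolise in one direction only.
- Gain: a plain ketone.
- Demand: the C8 hydroxyl must stay a spectator as its alkoxide.

**7 from 6.** Change: C3=O back to C3(H)–OH.
- Reason: only one secondary alcohol is present.
- Gain: the oxidation level of the enzymatic product is reached.
- Demand: a neutral oxidant that leaves the alkene and the tertiary alcohol alone.

**6 from 5.** Bond cut: C13=CH2.
- Reason: the alkene partner for ring closure comes from a methyl ketone while C3 is still an alcohol, so no second ketone competes.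
- Gain: one carbon is removed.
- Demand: olefination of a δ-hydroxy ketone that rests partly as its hemiketal.

**5 from 2 (through 4 and 3).** Bonds restored: C13–C14 and C14–C15.
- Reason: the native vinyl carbinol cannot be closed to ring C, because it would give the six-membered ether at C13. It is traded for the ketone.
- Gain: the natural side chain, and with it a commercial skeleton, is reached.
- Demand: cleavage of one alkene and of the triol derived from it without touching the isolated hydroxyls.

**2 from 1.** Bond cut: C3–O, back to C3–H.
- Reason: this is the single change that separates the functionalised decalin from a bulk terpene bringing C5, C8, C9, C10 and the C8 oxygen in enantiopure form.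
- Gain: the largest of the route, since the precursor is purchased.
- Demand: site selectivity for C3 against the innately preferred C2, which only a binding pocket can give.

## Other disconnections considered

**Alternative 1:** (the first that comes to mind)
- Cut: C3–Br, C4–C5, C9–C10 and C8–O together.
- Forward key step: bromonium-initiated bicyclisation of (5E,9E)-farnesylacetone A1, terminated by the carbonyl oxygen. This gives the bromo enol ether A2, which is hydrolysed to the bromo hydroxy ketone A3. Methylenation, allylation, ring-closing metathesis and epoxidation follow.
- Ground for preferring the chosen plan: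
  - The plan is shorter, but Br+ must pick the terminal one of three nearly equal trisubstituted alkenes and one of its enantiotopic faces.
  - Bromonium ions pass Br+ on to free alkenes, which erodes any induced enantiomeric excess.
  - The cascade can leak by proton loss after the first ring.
  - Five stereocentres would then arrive racemic or scalemic, with nothing later to correct them. The chosen plan buys four of them enantiopure and sets the fifth under substrate control.

**Alternative 2:**
- Cut: the same four bonds, but ring C is made in the same event.
- Forward key step: A1 is turned into the oxetane A4 by double methylene transfer, and Br+ starts the cascade. The oxetane oxygen captures the C8 cation through a six-membered transition state to give the bicyclic oxetanium ion A5. Strain-driven heterolysis of its C13–O bond expands the six-membered ring to the eight-membered one, and proton loss gives the bromo-oxocene A6, ready for epoxidation.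
- Ground for preferring the chosen plan:
  - The idea is very short, but the C13 cation has three β-positions.
  - The C14–H bonds are the worst aligned with the breaking C13–O bond (about 120° within the four-membered ring) and are inductively deactivated by O–C15. The Δ12 and exocyclic isomers should therefore prevail over A6.
  - External nucleophiles can open A5 at the primary C15.
  - Absolute control is as weak as in Alternative 1.

**Alternative 3:**
- Cut: C3–Br directly to C3–H on the finished debromo skeleton A7 (from 1 by the chemistry of steps 2, 3 and 7–9).
- Forward key step: radical C–H bromination, or an iron/α-ketoglutarate halogenase.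
- Ground for preferring the chosen plan:
  - It would save four steps.
  - Small radical reagents choose the least hindered methylene and should give the 2α-bromide A8.
  - A C3 radical should take bromine from the open α face, anti to the axial C4 methyl, which leads to the axial 3α-bromide A9.
  - The C15–H bonds next to oxygen are weaker than any ring A bond.
  - A halogenase for this substrate class would first have to be evolved.
  - The chosen plan separates the two problems: the enzyme picks the site with oxygen, and the configuration is set by delivering hydrogen last.

Key step: step 1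

Assumption: labdane numbering is used throughout (C3 = CHBr, C8 = ether carbon of the decalin, C15 = OCH2), α/β refer to the usual projection with the C10 methyl β, and the P450 variant is taken to be made by standard expression in E. coli from a synthetic gene, as a catalyst and not as a starting material.

## Steps

Step 1
Reactants: 1 (−)-sclareol [(13R)-labd-14-ene-8α,13-diol]
Product: 2 3β-hydroxysclareol [(13R)-labd-14-ene-3β,8α,13-triol]
Conditions: C3-selective P450 BM3 (CYP102A1) variant, E. coli lysate, NADP+ (cat.), phosphite dehydrogenase, Na2HPO3, air, KPi buffer pH 8.0, EtOH (5% v/v), 25 °C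
Reagents that add atoms: dioxygen, O=O
Why: Cytochrome P450 monooxygenation: O2 is reductively activated at the haem to the ferryl porphyrin radical cation (compound I), which abstracts the equatorial β-hydrogen of C3 and returns OH to the short-lived C3 radical on the same face (hydrogen abstraction/oxygen rebound, retention). The closest known reaction type is the C3 hydroxylation of drimane and labdane A rings by engineered P450 BM3 variants and by fungal hydroxylases, so this is a known reaction on its known substrate class. No ring is closed. The one new stereocentre, C3 (S, 3β-OH), is controlled by the protein, which presents only the β-equatorial C–H to the iron; what the route carries on is the site, since C3 becomes sp2 in step 4 and its final configuration is set in step 10. The selectivity needed is C3 over C2 (the methylene that small radical and metal-oxo reagents prefer, being the least hindered), over C1, C6 and C7, over the tertiary C5–H and C9–H, and over the C14=C15 vinyl group. The substrate secures it by shape and polarity: a rigid rod with both hydroxyls (C8, C13) and the vinyl group at one end, which stays at the polar mouth of the substrate channel, and a purely hydrocarbon ring A at the other end, which is driven against the haem. There the C4 gem-dimethyl group fills the hydrophobic niche beside the porphyrin and leaves C3–Hβ as the C–H bond nearest to the ferryl oxygen, while C5–H and C9–H are α-axial and buried under the decalin. Over-oxidation to the 3-ketone would do little harm, because step 4 makes that ketone in any case.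

Step 2
Reactants: 2 3β-hydroxysclareol
Product: 5 3β,8α-dihydroxy-14,15-dinorlabdan-13-one, via labdane pentaol 3 (not isolated), via hydroxy aldehyde 4 (not isolated)
Conditions: OsO4 (cat.), NaIO4 (excess), 2,6-lutidine, dioxane–H2O 3:1, 23 °C
Reagents that add atoms: sodium periodate, [Na+].[O-]I(=O)(=O)=O; water, O (source of the two new oxygen atoms of 3; they leave again with C14 and C15, so 5 holds no new heavy atom)
Why: Lemieux–Johnson oxidation: the only alkene is dihydroxylated to 3, whose 13,14,15-triol unit is cleaved twice by periodate (C14–C15, then C13–C14 of 4), so that the carbinol carbon C13 becomes a methyl ketone. The C3 and C8 hydroxyls have no vicinal oxygen and are untouched; the C13 stereocentre is given up on purpose.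

Step 3
Reactants: 5 3β,8α-dihydroxy-14,15-dinorlabdan-13-one
Product: 6 13-methylidene-14,15-dinorlabdane-3β,8α-diol (side chain C11H2–C12H2–C13(CH3)=CH2)
Conditions: Ph3PCH3Br, KOt-Bu (excess of each), THF, 0 to 40 °C
Reagents that add atoms: methyltriphenylphosphonium bromide, C[P+](c1ccccc1)(c1ccccc1)c1ccccc1.[Br-]
Why: Wittig methylenation: excess ylide first takes the two hydroxyl protons, then drains the open δ-hydroxy ketone form from its hemiketal equilibrium. C3 is still an alcohol, so no second carbonyl competes, and no stereocentre is α to the ketone.

Step 4
Reactants: 6 13-methylidene-14,15-dinorlabdane-3β,8α-diol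
Product: 7 8α-hydroxy-13-methylidene-14,15-dinorlabdan-3-one
Conditions: TPAP (cat.), NMO, 4 Å MS, CH2Cl2, 23 °C
Reagents that add atoms: none
Why: Ley–Griffith oxidation: only the secondary C3 alcohol can be oxidised. The neutral medium avoids acid-catalysed addition of the C8 hydroxyl to the isopropenyl group, and C5 is not α to the new ketone, so no centre can epimerise.

Step 5
Reactants: 7 8α-hydroxy-13-methylidene-14,15-dinorlabdan-3-one
Product: 8 8α-hydroxy-13-methylidene-14,15-dinorlabd-2-en-3-yl trifluoromethanesulfonate
Conditions: KHMDS (2.2 equiv), THF, −78 °C; PhNTf2, −78 to 0 °C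
Reagents that add atoms: N-phenylbis(trifluoromethanesulfonimide), O=S(=O)(N(c1ccccc1)S(=O)(=O)C(F)(F)F)C(F)(F)F
Why: Enol triflation: C4 is quaternary, so deprotonation is possible at C2 only and a single Δ2 regioisomer should form. The second equivalent of base holds the C8 hydroxyl as a tertiary alkoxide that is too hindered to be sulfonylated at low temperature.

Step 6
Reactants: 8 8α-hydroxy-13-methylidene-14,15-dinorlabd-2-en-3-yl trifluoromethanesulfonate
Product: 9 3-bromo-13-methylidene-14,15-dinorlabd-2-en-8α-ol
Conditions: Ni(cod)2 (cat.), LiBr, DMA–THF, 23 °C
Reagents that add atoms: lithium bromide, [Li+].[Br-]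
Why: Nickel(0)-catalysed enol triflate–halide exchange: oxidative addition into C3–OTf, triflate/bromide exchange at Ni(II), C–Br reductive elimination. The sp2 carbon escapes the neopentyl ban on substitution, and the neutral room-temperature medium spares the tertiary alcohol and the isopropenyl group; no allyl ether is present yet.

Step 7
Reactants: 9 3-bromo-13-methylidene-14,15-dinorlabd-2-en-8α-ol
Product: 10 8α-allyloxy-3-bromo-13-methylidene-14,15-dinorlabd-2-ene
Conditions: KH, THF, 0 °C; allyl bromide, Bu4NI (cat.), 0 to 50 °C
Reagents that add atoms: allyl bromide, C=CCBr
Why: Williamson etherification of the potassium alkoxide with a small, highly SN2-active electrophile. The C8–O bond is not broken, so C8 keeps its configuration, and the ring alkenyl bromide has no pathway for elimination.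

Step 8
Reactants: 10 8α-allyloxy-3-bromo-13-methylidene-14,15-dinorlabd-2-ene
Product: 11 (13Z)-3-bromo-8α,15-epoxylabda-2,13-diene (tricyclic oxocene)
Conditions: Hoveyda–Grubbs II (cat.), 1,4-benzoquinone (cat.), toluene (1 mM), 80 °C, Ar purge
Reagents that add atoms: none
Why: Ring-closing metathesis: the catalyst loads on the allyl ether and closes onto the 1,1-disubstituted alkene with loss of ethylene; the eight-membered ring admits only the Z alkene. The diequatorial, gauche O–C8–C9–C11 array and the fully substituted C8 pre-fold the chain, benzoquinone suppresses allyl-to-propenyl isomerisation, and the hindered trisubstituted bromoalkene does not engage.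

Step 9
Reactants: 11 (13Z)-3-bromo-8α,15-epoxylabda-2,13-diene
Product: 12 (13R,14S)-3-bromo-8α,15:13,14-diepoxylabd-2-ene
Conditions: DMDO, acetone–CH2Cl2, −20 °C
Reagents that add atoms: dimethyldioxirane, CC1(C)OO1
Why: Concerted syn epoxidation by a dioxirane, acid-free. C11–C12 must stay anti to C9–C10 (the other rotamer runs into the axial methyls C17 and C20), so ring C gains room by turning O–C15 down, anti to C17; the inner face of C13=C14 then looks at H9α and the C11 hydrogens, and the open outer face (β in projection) should give 13R,14S. The bromoalkene is electron-poor and flanked by C4, so it should stay.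

Step 10
Reactants: 12 (13R,14S)-3-bromo-8α,15:13,14-diepoxylabd-2-ene
Product: 13 (3S,13R,14S)-3β-bromo-8α,15:13,14-diepoxylabdane (target)
Conditions: Mn(dpm)3 (cat.), PhSiH3, t-BuOOH, i-PrOH, 23 °C
Reagents that add atoms: none
Why: Metal-hydride hydrogen atom transfer hydrogenation, a reaction type known to reduce haloalkenes with retention of the halogen. H• goes to the less hindered C2 and gives the bromine-stabilised C3 radical rather than a β-bromo radical that would expel Br•. The second hydrogen reaches C3 from the axial α face, anti to the axial 4β-methyl and away from the C10 methyl, so bromine ends equatorial (3S); epoxide and ether are spectators and no other alkene is left.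

## Compound list

1 | (−)-sclareol, (13R)-labd-14-ene-8α,13-diol | CC1(C)CCC[C@]2(C)[C@@H](CC[C@@](C)(O)C=C)[C@](C)(O)CC[C@@H]12 | starting material
2 | 3β-hydroxysclareol | CC1(C)[C@@H](O)CC[C@]2(C)[C@@H](CC[C@@](C)(O)C=C)[C@](C)(O)CC[C@@H]12 | intermediate
3 | labdane-3β,8α,13,14,15-pentaol (C14 epimers, not isolated) | CC1(C)[C@@H](O)CC[C@]2(C)[C@@H](CC[C@@](C)(O)C(O)CO)[C@](C)(O)CC[C@@H]12 | intermediate
4 | 3β,8α,13-trihydroxy-15-norlabdan-14-al (not isolated) | CC1(C)[C@@H](O)CC[C@]2(C)[C@@H](CC[C@@](C)(O)C=O)[C@](C)(O)CC[C@@H]12 | intermediate
5 | 3β,8α-dihydroxy-14,15-dinorlabdan-13-one | CC1(C)[C@@H](O)CC[C@]2(C)[C@@H](CCC(C)=O)[C@](C)(O)CC[C@@H]12 | intermediate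
6 | 13-methylidene-14,15-dinorlabdane-3β,8α-diol | CC1(C)[C@@H](O)CC[C@]2(C)[C@@H](CCC(C)=C)[C@](C)(O)CC[C@@H]12 | intermediate
7 | 8α-hydroxy-13-methylidene-14,15-dinorlabdan-3-one | CC1(C)C(=O)CC[C@]2(C)[C@@H](CCC(C)=C)[C@](C)(O)CC[C@@H]12 | intermediate
8 | 8α-hydroxy-13-methylidene-14,15-dinorlabd-2-en-3-yl trifluoromethanesulfonate | CC1(C)C(OS(=O)(=O)C(F)(F)F)=CC[C@]2(C)[C@@H](CCC(C)=C)[C@](C)(O)CC[C@@H]12 | intermediate
9 | 3-bromo-13-methylidene-14,15-dinorlabd-2-en-8α-ol | CC1(C)C(Br)=CC[C@]2(C)[C@@H](CCC(C)=C)[C@](C)(O)CC[C@@H]12 | intermediate
10 | 8α-allyloxy-3-bromo-13-methylidene-14,15-dinorlabd-2-ene | CC1(C)C(Br)=CC[C@]2(C)[C@@H](CCC(C)=C)[C@](C)(OCC=C)CC[C@@H]12 | intermediate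
11 | (13Z)-3-bromo-8α,15-epoxylabda-2,13-diene | CC1(C)C(Br)=CC[C@]2(C)[C@H]3CC/C(C)=C\CO[C@]3(C)CC[C@@H]12 | intermediate
12 | (13R,14S)-3-bromo-8α,15:13,14-diepoxylabd-2-ene | CC1(C)C(Br)=CC[C@]2(C)[C@H]3CC[C@@]4(C)O[C@H]4CO[C@]3(C)CC[C@@H]12 | intermediate
13 | (3S,13R,14S)-3β-bromo-8α,15:13,14-diepoxylabdane, CNP0311742.2 | CC1(C)[C@@H](Br)CC[C@]2(C)[C@H]3CC[C@@]4(C)O[C@H]4CO[C@]3(C)CC[C@@H]12 | target

## Step count and least certain steps

Total step count: 10. Longest linear sequence: 10 steps (fully linear from 1).

**Risk at step 1 (key step).** Hydroxylation may spread over C2, C3 and the C4 methyl groups, or stall at low conversion, because a poorly soluble non-native diol binds loosely and uncoupling then burns cofactor.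

The fallback sets out from 1 and comes back at 7. It inverts the order of events and replaces the enzyme with a small-molecule catalyst. Lemieux–Johnson cleavage of 1 gives 8α-hydroxy-14,15-dinorlabdan-13-one F1. Non-directed methylene oxidation with a bulky non-haem iron catalyst (Fe(PDP) type, H2O2, AcOH) should attack ring A, the part most remote from the electron-withdrawing oxygens. It should give the C2 and C3 ketones, from which 8α-hydroxy-14,15-dinorlabdane-3,13-dione F2 is separated. One equivalent of Ph3P=CH2 methylenates the unhindered C13 ketone of F2 and leaves the neopentyl C3 ketone, which gives 7.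

**Risk at step 10.** Three things may go wrong.
- Bromine may be lost, either by hydrogen transfer to C3 followed by β-scission or by bromine abstraction by silyl radicals.
- Hydrogen transfer to an alkene flanked by C4 may be sluggish.
- Facial selectivity at the C3 radical may be incomplete.

The fallback sets out from 7 and comes back at 13. It makes the same α-bromo C3 radical by halogen abstraction and sets C3 before ring C is built. Compound 7 is condensed with hydrazine to 8α-hydroxy-13-methylidene-14,15-dinorlabdan-3-one hydrazone F3. Oxidative bromination (CuBr2, t-BuOLi, THF) gives 3,3-dibromo-13-methylidene-14,15-dinorlabdan-8α-ol F4. One bromine is removed with Bu3SnH (1 equiv), Et3B/air. Hydrogen again arrives from the α face, giving 3β-bromo-13-methylidene-14,15-dinorlabdan-8α-ol F5. Allylation as in step 7 gives 8α-allyloxy-3β-bromo-13-methylidene-14,15-dinorlabdane F6. Metathesis as in step 8 gives (13Z)-3β-bromo-8α,15-epoxylabd-13-ene F7, and epoxidation as in step 9 gives 13.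

**Risk at step 8.** Oligomerisation through the allyl terminus and allyl-to-propenyl isomerisation may outrun closure, because the 1,1-disubstituted alkene engages slowly and the ring is medium-sized.

The fallback sets out from 10 and comes back at 11. It forms C13=C14 by reductive carbonyl coupling. Both terminal alkenes of 10 are cleaved (OsO4 cat., NaIO4), with the hindered bromoalkene left, to give 3-bromo-8α-(2-oxoethoxy)-14,15-dinorlabd-2-en-13-one F8. An intramolecular McMurry coupling (TiCl3, Zn–Cu, DME, slow addition) closes the ring to 11.

**Risk at step 9.** Facial selectivity may be poor or reversed if ring C populates a second conformer.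

The fallback sets out from 11 and comes back at 12. It reverses the facial sense through a halohydrin. NBS in aqueous acetone puts bromonium on the face that the dioxirane prefers. Water opens it at the tertiary C13 from the other face to give (13R,14R)-3,14-dibromo-8α,15-epoxylabd-2-en-13-ol F9 (13β-OH, 14α-Br). K2CO3 in MeOH then closes the β-epoxide 12 by inversion at C14.

**Risk at step 7.** Alkylation of the hindered tertiary alkoxide may stay incomplete.

The fallback sets out from 9 and comes back at 10. It replaces SN2 alkylation with a π-allyl electrophile under neutral conditions: allyl tert-butyl carbonate, Pd2(dba)3, dppb, THF, 60 °C. The flanking quaternary C4 should keep the alkenyl bromide out of oxidative addition. No new compound is made.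

## Further compounds

F1 | step 1 | 8α-hydroxy-14,15-dinorlabdan-13-one | CC1(C)CCC[C@]2(C)[C@@H](CCC(C)=O)[C@](C)(O)CC[C@@H]12
F2 | step 1 | 8α-hydroxy-14,15-dinorlabdane-3,13-dione | CC1(C)C(=O)CC[C@]2(C)[C@@H](CCC(C)=O)[C@](C)(O)CC[C@@H]12
F3 | step 10 | 8α-hydroxy-13-methylidene-14,15-dinorlabdan-3-one hydrazone | CC1(C)C(=NN)CC[C@]2(C)[C@@H](CCC(C)=C)[C@](C)(O)CC[C@@H]12
F4 | step 10 | 3,3-dibromo-13-methylidene-14,15-dinorlabdan-8α-ol | CC1(C)C(Br)(Br)CC[C@]2(C)[C@@H](CCC(C)=C)[C@](C)(O)CC[C@@H]12
F5 | step 10 | 3β-bromo-13-methylidene-14,15-dinorlabdan-8α-ol | CC1(C)[C@@H](Br)CC[C@]2(C)[C@@H](CCC(C)=C)[C@](C)(O)CC[C@@H]12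
F6 | step 10 | 8α-allyloxy-3β-bromo-13-methylidene-14,15-dinorlabdane | CC1(C)[C@@H](Br)CC[C@]2(C)[C@@H](CCC(C)=C)[C@](C)(OCC=C)CC[C@@H]12
F7 | step 10 | (13Z)-3β-bromo-8α,15-epoxylabd-13-ene | CC1(C)[C@@H](Br)CC[C@]2(C)[C@H]3CC/C(C)=C\CO[C@]3(C)CC[C@@H]12
F8 | step 8 | 3-bromo-8α-(2-oxoethoxy)-14,15-dinorlabd-2-en-13-one | CC1(C)C(Br)=CC[C@]2(C)[C@@H](CCC(C)=O)[C@](C)(OCC=O)CC[C@@H]12
F9 | step 9 | (13R,14R)-3,14-dibromo-8α,15-epoxylabd-2-en-13-ol | CC1(C)C(Br)=CC[C@]2(C)[C@H]3CC[C@@](C)(O)[C@H](Br)CO[C@]3(C)CC[C@@H]12
F0 | step 7 | none | none
A1 | alternative 1 | (5E,9E)-farnesylacetone | CC(C)=CCC/C(C)=C/CC/C(C)=C/CCC(C)=O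
A2 | alternative 1 | 3β-bromo-8α,13-epoxy-14,15-dinorlabd-12-ene | CC1(C)[C@@H](Br)CC[C@]2(C)[C@H]3CC=C(C)O[C@]3(C)CC[C@@H]12
A3 | alternative 1 | 3β-bromo-8α-hydroxy-14,15-dinorlabdan-13-one | CC1(C)[C@@H](Br)CC[C@]2(C)[C@@H](CCC(C)=O)[C@](C)(O)CC[C@@H]12
A4 | alternative 2 | 2-methyl-2-[(3E,7E)-4,8,12-trimethyltrideca-3,7,11-trienyl]oxetane | CC(C)=CCC/C(C)=C/CC/C(C)=C/CCC1(C)CCO1
A5 | alternative 2 | 3β-bromo-8α,13:13,15-bridged oxetanium ion | CC1(C)[C@@H](Br)CC[C@]2(C)[C@H]3CCC4(C)CC[O+]4[C@]3(C)CC[C@@H]12
A6 | alternative 2 | (13Z)-3β-bromo-8α,15-epoxylabd-13-ene | CC1(C)[C@@H](Br)CC[C@]2(C)[C@H]3CC/C(C)=C\CO[C@]3(C)CC[C@@H]12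
A7 | alternative 3 | (13R,14S)-8α,15:13,14-diepoxylabdane | CC1(C)CCC[C@]2(C)[C@H]3CC[C@@]4(C)O[C@H]4CO[C@]3(C)CC[C@@H]12
A8 | alternative 3 | (13R,14S)-2α-bromo-8α,15:13,14-diepoxylabdane | CC1(C)C[C@H](Br)C[C@]2(C)[C@H]3CC[C@@]4(C)O[C@H]4CO[C@]3(C)CC[C@@H]12
A9 | alternative 3 | (13R,14S)-3α-bromo-8α,15:13,14-diepoxylabdane | CC1(C)[C@H](Br)CC[C@]2(C)[C@H]3CC[C@@]4(C)O[C@H]4CO[C@]3(C)CC[C@@H]12
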